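The earlier runs and the new flask come from a simulation for substances that don't exist.

the same everywhere: free catalyst 0.16 mol%
- summer: substrate 0.15 M; reagent 1.5 equiv; temperature −22 °C; run made earlier
- winter: substrate 0.22 M; reagent 1.5 equiv; temperature −6 °C; run made earlier
- north: substrate 0.30 M; reagent 1.50 equiv; at 0 °C until 3.0 h, from then on at −30 °C; time 6.0 h
- south: substrate 0.30 M; reagent 1.50 equiv; at −30 °C throughout; time 12 h

| run | time / h | target / % | substrate / % |
|---|---|---|---|
| summer | 1.33 | 3 | 97 |
| summer | 4.00 | 7 | 90 |
| summer | 6.00 | 12 | 90 |
| summer | 8.00 | 13 | 85 |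
| summer | 15.0 | 26 | 71 |
| winter | 1.00 | 11 | 87 |
| winter | 2.00 | 20 | 79 |
| winter | 3.00 | 27 | 71 |
| winter | 4.00 | 31 | 65 |
| winter | 5.00 | 43 | 57 |

(readings scatter by 1.5 percentage points)



- the winner by amount of target, in percent of the substrate charged; "neither" if no more than 2 percentage points parts them (north / south / neither)
- how much target is there at the end, in percent of the substrate charged: north
- how much target is there at the end, in percent of the substrate charged: south

- I decided to treat north as a warm hold plus a small cold correction, which needed two time constants, one at each temperature of the recipe.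
- The last readings, read as first-order decay, gave 49.8 h at −22 °C and 8.89 h at −6 °C, so the time constant changed by a factor e for every 9.29 K. I left the difference in c(substrate) between those runs out of this reckoning.
- Carried along that line, my estimated time constants came to 4.66 h at 0 °C and 118 h at −30 °C, a ratio of 25.3.
- I then summed hours held over time constant across the legs, the dose 0.669, with the target fraction taken as one minus the exponential of minus the dose. North's cold leg added 0.0254 to the warm leg's 0.644, and south's dose was 0.102, so I expected 48.8% of target in north and 9.70% in south.
- The forecast named north, with 53% for north and 21% for south, both higher than my figures; it scaled the rate with concentration, which my reckoning did not, and it warned that the “concentration order is unproven”.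
- The flasks gave 48.5% in north and 14.8% in south, so north won; south stood 6.2 percentage points below the forecast and above my figure.

    substrate + catalyst intermediate B → catalyst intermediate C (k = 0.300 M⁻¹ s⁻¹, Ea = 48.0 kJ mol⁻¹)
    catalyst intermediate C ⇌ catalyst intermediate D (K = 0.880, k = 1.20 s⁻¹, Ea = 70.0 kJ mol⁻¹, ΔH = −44.0 kJ mol⁻¹)
    reagent + free catalyst ⇌ catalyst intermediate A (K = 2.50 M⁻¹, k = 1.60 M⁻¹ s⁻¹, Ea = 43.0 kJ mol⁻¹, ΔH = −25.0 kJ mol⁻¹)
    catalyst intermediate A ⇌ released group + catalyst intermediate B (K = 0.320 M, k = 0.170 s⁻¹, Ea = 64.0 kJ mol⁻¹, ΔH = −3.00 kJ mol⁻¹)
    catalyst intermediate D → free catalyst + target (k = 8.00 s⁻¹, Ea = 52.0 kJ mol⁻¹)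
    (constants at 0 °C)

- In north, the exchange of reagent and free catalyst with catalyst intermediate A, taken by that step alone, had a relaxation half-life of 0.183 min at the end of a cold hold lasting 3.00 h. Across that hold, catalyst intermediate A rose from 25.7% to 40.0% while free catalyst fell from 36.5% to 16.3%, a shift my single dose does not show.
- For the neighbour of north with 0.64 mol% of free catalyst, scaling the dose with loading gave 2.68, hence 93.1%; the simulation gave 88.9%.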